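## Retrosynthetic overview

1. Target 27 comes from chlororesorcinol 26 by oxidation with (KSO3)2NO; 26 comes from its bis-MOM ether 24.
2. Key disconnection C9–C10 (carbinol carbon to alkene carbon): C9 enters as a nucleophile, the geminal bis(boronate) 13 (a masked aldehyde used as an acyl-anion-type donor), and C10 as the electrophilic alkenyl bromide 22. Asymmetric Pd coupling, then C–B oxidation, sets 9S.
3. 13 comes from vinyl ketone 11 (1,1-diboration); 11 from enone 7 by vinyl conjugate addition anti to the C4 methyl (quaternary centre) and enolate methylation.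
4. 7 comes from (R)-4-methylcyclohexenone 5, made from propanal and methyl vinyl ketone (organocatalytic Michael addition, aldol condensation).
5. 22 comes from orcinol (MOM protection, ortho-lithiation/butynylation, chlorination, hydrozirconation–bromination). Only the cyclohexanone ring is built (step 2); the benzene ring is bought and becomes the quinone in the last step.

The enantiomer of the TADDOL-derived phosphoramidite is chosen so that the coupling in step 10 gives the 9S boronate.

## Route

Step 1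
Reactants: 1 propanal; 2 but-3-en-2-one
Product: 3 (R)-2-methyl-5-oxohexanal
Conditions: (S)-diphenylprolinol methyl ether (5 mol%), ethyl 3,4-dihydroxybenzoate (20 mol%), neat, 4 °C
Reagents that add atoms: none
Why: Enamine-catalysed asymmetric Michael addition (diarylprolinol ether catalysis): the bulky group of the (S)-catalyst shields one face of the E-enamine of propanal, so the enone adds to the open Si face and sets the 2R centre that becomes ring C4.

Step 2
Reactants: 3 (R)-2-methyl-5-oxohexanal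
Product: 5 (R)-4-methylcyclohex-2-en-1-one, via aldol adduct 4 (not isolated)
Conditions: 0.1 M aq KOH, nBu4NOH (cat.), Et2O/THF, reflux
Reagents that add atoms: none
Why: Intramolecular aldol condensation: the methyl-ketone enolate closes the six-membered ring onto the aldehyde and 4 loses water to the enone faster than the stereocentre epimerises in the dilute base.

Step 3
Reactants: 5 (R)-4-methylcyclohex-2-en-1-one
Product: 7 (R)-3,4-dimethylcyclohex-2-en-1-one, via lithium enolate 6 (not isolated)
Conditions: Me2CuLi (from MeLi, CuI), Et2O, −78 °C; then PhS(Cl)=NtBu, THF, −78 °C → rt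
Reagents that add atoms: lithium dimethylcuprate, [Li+].C[Cu-]C
Why: Cuprate conjugate addition followed by Mukaiyama dehydrogenation of enolate 6 in the same flask (sulfur attaches at C2, syn-elimination removes the C3 hydrogen) is a one-pot β-methylation of the enone that leaves the C4 centre untouched.

Step 4
Reactants: 7 (R)-3,4-dimethylcyclohex-2-en-1-one; 8 vinylmagnesium bromide
Product: 11 (2R,3S,4R)-3-ethenyl-2,3,4-trimethylcyclohexan-1-one, via bromomagnesium enolate 9 (not isolated), via C2-epimeric ketone 10 (not isolated)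
Conditions: 8 (2 equiv), CuBr·SMe2 (20 mol%), THF, −40 °C; MeI (5 equiv), HMPA, −40 → 0 °C; then NaOMe (cat.), MeOH, rt
Reagents that add atoms: iodomethane, CI
Why: Copper-catalysed conjugate addition delivers vinyl anti to the C4 methyl (axial attack on the half-chair), setting the quaternary centre 3S with the C3 and C4 methyls cis; the regiodefined enolate 9 is C-methylated and base equilibration of the kinetic epimer 10 puts the C2 methyl equatorial (2R, all-cis, estimated about 4:1, minor epimer recycled).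

Step 5
Reactants: 11 (2R,3S,4R)-3-ethenyl-2,3,4-trimethylcyclohexan-1-one
Product: 13 (2R,3S,4R)-3-[2,2-bis(4,4,5,5-tetramethyl-1,3,2-dioxaborolan-2-yl)ethyl]-2,3,4-trimethylcyclohexan-1-one, via alkenylboronate 12 (not isolated)
Conditions: B2pin2 (1.5 equiv), Ni(cod)2 (10 mol%), Cy-Xantphos (10 mol%), toluene, 80 °C
Reagents that add atoms: bis(pinacolato)diboron, CC1(C)OB(OC1(C)C)B1OC(C)(C)C(C)(C)O1
Why: Nickel-catalysed 1,1-diboration of a terminal alkene: boryl–nickel insertion and β-hydride elimination give 12, the nickel hydride re-adds with nickel on the boron-bearing carbon and C–B reductive elimination gives the geminal bis(boronate), a masked aldehyde; the quaternary neighbour blocks chain walking and no stereocentre is formed.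

Step 6
Reactants: 14 5-methylbenzene-1,3-diol (orcinol)
Product: 16 1,3-bis(methoxymethoxy)-5-methylbenzene, via mono-MOM ether 15 (not isolated)
Conditions: MOMCl (2.5 equiv), iPr2NEt (3 equiv), CH2Cl2, 0 °C → rt
Reagents that add atoms: chloromethyl methyl ether, COCCl
Why: Twofold O-alkylation of the phenols (Williamson-type acetal formation) protects them and makes them ortho-directing groups.

Step 7
Reactants: 16 1,3-bis(methoxymethoxy)-5-methylbenzene; 17 1-bromobut-2-yne
Product: 19 2-(but-2-yn-1-yl)-1,3-bis(methoxymethoxy)-5-methylbenzene, via aryllithium 18 (not isolated)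
Conditions: nBuLi (1.1 equiv), TMEDA, THF, 0 °C; then 17, −78 °C → rt
Reagents that add atoms: none
Why: Directed ortho-metalation at the position flanked by both OMOM groups, then SN2 alkylation of the aryllithium at the primary propargylic bromide (SN2′ attack at the methyl-bearing alkyne carbon is disfavoured, and no copper is present).

Step 8
Reactants: 19 2-(but-2-yn-1-yl)-1,3-bis(methoxymethoxy)-5-methylbenzene
Product: 20 2-(but-2-yn-1-yl)-4-chloro-1,3-bis(methoxymethoxy)-5-methylbenzene
Conditions: NCS (1.05 equiv), DMF, rt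
Reagents that add atoms: N-chlorosuccinimide, O=C1CCC(=O)N1Cl
Why: Electrophilic aromatic chlorination at one of the two free positions, which are equivalent by symmetry, so only one monochloride can form.

Step 9
Reactants: 20 2-(but-2-yn-1-yl)-4-chloro-1,3-bis(methoxymethoxy)-5-methylbenzene
Product: 22 2-[(2E)-3-bromobut-2-en-1-yl]-4-chloro-1,3-bis(methoxymethoxy)-5-methylbenzene, via alkenylzirconocene chloride 21 (not isolated)
Conditions: Cp2Zr(H)Cl (1.6 equiv), THF, rt then 45 °C; NBS, 0 °C
Reagents that add atoms: N-bromosuccinimide, O=C1CCC(=O)N1Br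
Why: Hydrozirconation is a syn addition that, after equilibration with excess Cp2Zr(H)Cl, places zirconium on the less hindered methyl-bearing alkyne carbon (expected about 9:1), and bromodezirconation with retention gives the E-alkenyl bromide.

Step 10
Reactants: 13 (2R,3S,4R)-3-[2,2-bis(4,4,5,5-tetramethyl-1,3,2-dioxaborolan-2-yl)ethyl]-2,3,4-trimethylcyclohexan-1-one; 22 2-[(2E)-3-bromobut-2-en-1-yl]-4-chloro-1,3-bis(methoxymethoxy)-5-methylbenzene
Product: 24 (2R,3S,4R)-3-[(2S,3E)-5-[3-chloro-2,6-bis(methoxymethoxy)-4-methylphenyl]-2-hydroxy-3-methylpent-3-en-1-yl]-2,3,4-trimethylcyclohexan-1-one, via allylic boronate 23 (not isolated)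
Conditions: 13 (1.2 equiv), Pd(OAc)2 (5 mol%), TADDOL-derived phosphoramidite (10 mol%, whichever enantiomer delivers the 9S boronate), 8 M aq KOH, THF, rt; then 3 M NaOH, 30% H2O2, 0 °C
Reagents that add atoms: hydrogen peroxide, OO
Why: Enantiotopic-group-selective Suzuki–Miyaura coupling of a geminal bis(boronate): 13 is a masked aldehyde whose carbon reacts as the nucleophile, so the future carbinol carbon C9 is joined as an acyl-anion-type donor to the electrophilic alkenyl carbon of 22 (two centres that are both electrophiles in the usual aldehyde plus vinyl halide pairing); the chiral palladium–phosphoramidite complex chooses which boron transmetalates and so fixes C9 as S in 23, the alkene geometry is retained, and the remaining C–B bond is oxidised with retention.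

Step 11
Reactants: 24 (2R,3S,4R)-3-[(2S,3E)-5-[3-chloro-2,6-bis(methoxymethoxy)-4-methylphenyl]-2-hydroxy-3-methylpent-3-en-1-yl]-2,3,4-trimethylcyclohexan-1-one
Product: 26 (2R,3S,4R)-3-[(2S,3E)-5-(3-chloro-2,6-dihydroxy-4-methylphenyl)-2-hydroxy-3-methylpent-3-en-1-yl]-2,3,4-trimethylcyclohexan-1-one, via tris(trimethylsilyl) ether 25 (not isolated)
Conditions: TMSOTf (6 equiv), 2,2′-bipyridyl (9 equiv), CH2Cl2, 0 °C → rt; then H2O, rt (dilute citric acid work-up)
Reagents that add atoms: none
Why: Silyl triflate/2,2′-bipyridyl cleavage of aryl methoxymethyl acetals through pyridinium intermediates works without protic acid, which spares the ionisable allylic alcohol; the silyl ethers of 25 are hydrolysed on adding water and no stereocentre is touched.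

Step 12
Reactants: 26 (2R,3S,4R)-3-[(2S,3E)-5-(3-chloro-2,6-dihydroxy-4-methylphenyl)-2-hydroxy-3-methylpent-3-en-1-yl]-2,3,4-trimethylcyclohexan-1-one
Product: 27 2-chloro-5-hydroxy-6-[(2E,4S)-4-hydroxy-3-methyl-5-[(1S,2R,6R)-1,2,6-trimethyl-3-oxocyclohexyl]pent-2-en-1-yl]-3-methylcyclohexa-2,5-diene-1,4-dione
Conditions: (KSO3)2NO (3 equiv), aq KH2PO4, acetone/H2O, 0 °C → rt
Reagents that add atoms: potassium nitrosodisulfonate, [K+].[K+].[O]N(S(=O)(=O)[O-])S(=O)(=O)[O-]
Why: Teuber oxidation: the only free ring position, para to the hydroxyl next to the chlorine-bearing carbon, is oxidised to the para-quinone and the other hydroxyl stays as the hydroxyquinone OH; the alcohol, ketone and alkene are inert.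

## Compound list

1 | propanal | CCC=O | starting material
2 | but-3-en-2-one (methyl vinyl ketone) | CC(=O)C=C | starting material
3 | (R)-2-methyl-5-oxohexanal | O=C[C@H](C)CCC(C)=O | intermediate
4 | (4R)-3-hydroxy-4-methylcyclohexan-1-one (C3 epimers) | O=C1CC(O)[C@H](C)CC1 | intermediate
5 | (R)-4-methylcyclohex-2-en-1-one | O=C1C=C[C@H](C)CC1 | intermediate
6 | lithium (3S,4R)-3,4-dimethylcyclohex-1-en-1-olate | [Li+].[O-]C1=C[C@@H](C)[C@H](C)CC1 | intermediate
7 | (R)-3,4-dimethylcyclohex-2-en-1-one | O=C1C=C(C)[C@H](C)CC1 | intermediate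
8 | vinylmagnesium bromide | C=C[Mg]Br | starting material
9 | bromomagnesium (3S,4R)-3-ethenyl-3,4-dimethylcyclohex-1-en-1-olate | Br[Mg]OC1=C[C@@](C)(C=C)[C@H](C)CC1 | intermediate
10 | (2S,3S,4R)-3-ethenyl-2,3,4-trimethylcyclohexan-1-one | C=C[C@@]1(C)[C@H](C)CCC(=O)[C@H]1C | intermediate
11 | (2R,3S,4R)-3-ethenyl-2,3,4-trimethylcyclohexan-1-one | C=C[C@@]1(C)[C@H](C)CCC(=O)[C@@H]1C | intermediate
12 | (2R,3R,4R)-2,3,4-trimethyl-3-[(E)-2-(4,4,5,5-tetramethyl-1,3,2-dioxaborolan-2-yl)ethenyl]cyclohexan-1-one (same spatial arrangement as 11) | CC1(C)OB(/C=C/[C@@]2(C)[C@H](C)CCC(=O)[C@@H]2C)OC1(C)C | intermediate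
13 | (2R,3S,4R)-3-[2,2-bis(4,4,5,5-tetramethyl-1,3,2-dioxaborolan-2-yl)ethyl]-2,3,4-trimethylcyclohexan-1-one | CC1(C)OB(OC1(C)C)C(B1OC(C)(C)C(C)(C)O1)C[C@@]2(C)[C@H](C)CCC(=O)[C@@H]2C | intermediate
14 | 5-methylbenzene-1,3-diol (orcinol) | Cc1cc(O)cc(O)c1 | starting material
15 | 3-(methoxymethoxy)-5-methylphenol | Cc1cc(O)cc(OCOC)c1 | intermediate
16 | 1,3-bis(methoxymethoxy)-5-methylbenzene | Cc1cc(OCOC)cc(OCOC)c1 | intermediate
17 | 1-bromobut-2-yne | CC#CCBr | starting material
18 | [2,6-bis(methoxymethoxy)-4-methylphenyl]lithium | [Li]c1c(OCOC)cc(C)cc1OCOC | intermediate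
19 | 2-(but-2-yn-1-yl)-1,3-bis(methoxymethoxy)-5-methylbenzene | CC#CCc1c(OCOC)cc(C)cc1OCOC | intermediate
20 | 2-(but-2-yn-1-yl)-4-chloro-1,3-bis(methoxymethoxy)-5-methylbenzene | CC#CCc1c(OCOC)cc(C)c(Cl)c1OCOC | intermediate
21 | chlorobis(cyclopentadienyl)[(2E)-4-[3-chloro-2,6-bis(methoxymethoxy)-4-methylphenyl]but-2-en-2-yl]zirconium | C/C(=C\Cc1c(OCOC)cc(C)c(Cl)c1OCOC)[Zr](Cl)(C1C=CC=C1)C1C=CC=C1 | intermediate
22 | 2-[(2E)-3-bromobut-2-en-1-yl]-4-chloro-1,3-bis(methoxymethoxy)-5-methylbenzene | Cc1cc(OCOC)c(C/C=C(\C)Br)c(OCOC)c1Cl | intermediate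
23 | (2R,3S,4R)-3-[(2S,3E)-5-[3-chloro-2,6-bis(methoxymethoxy)-4-methylphenyl]-3-methyl-2-(4,4,5,5-tetramethyl-1,3,2-dioxaborolan-2-yl)pent-3-en-1-yl]-2,3,4-trimethylcyclohexan-1-one | Cc1cc(OCOC)c(C/C=C(\C)[C@@H](B2OC(C)(C)C(C)(C)O2)C[C@@]3(C)[C@H](C)CCC(=O)[C@@H]3C)c(OCOC)c1Cl | intermediate
24 | (2R,3S,4R)-3-[(2S,3E)-5-[3-chloro-2,6-bis(methoxymethoxy)-4-methylphenyl]-2-hydroxy-3-methylpent-3-en-1-yl]-2,3,4-trimethylcyclohexan-1-one | Cc1cc(OCOC)c(C/C=C(\C)[C@@H](O)C[C@@]2(C)[C@H](C)CCC(=O)[C@@H]2C)c(OCOC)c1Cl | intermediate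
25 | (2R,3S,4R)-3-[(2S,3E)-5-[3-chloro-4-methyl-2,6-bis(trimethylsilyloxy)phenyl]-3-methyl-2-(trimethylsilyloxy)pent-3-en-1-yl]-2,3,4-trimethylcyclohexan-1-one | Cc1cc(O[Si](C)(C)C)c(C/C=C(\C)[C@@H](O[Si](C)(C)C)C[C@@]2(C)[C@H](C)CCC(=O)[C@@H]2C)c(O[Si](C)(C)C)c1Cl | intermediate
26 | (2R,3S,4R)-3-[(2S,3E)-5-(3-chloro-2,6-dihydroxy-4-methylphenyl)-2-hydroxy-3-methylpent-3-en-1-yl]-2,3,4-trimethylcyclohexan-1-one | Cc1cc(O)c(C/C=C(\C)[C@@H](O)C[C@@]2(C)[C@H](C)CCC(=O)[C@@H]2C)c(O)c1Cl | intermediate
27 | 2-chloro-5-hydroxy-6-[(2E,4S)-4-hydroxy-3-methyl-5-[(1S,2R,6R)-1,2,6-trimethyl-3-oxocyclohexyl]pent-2-en-1-yl]-3-methylcyclohexa-2,5-diene-1,4-dione | CC1=C(Cl)C(=O)C(C/C=C(\C)[C@@H](O)C[C@@]2(C)[C@H](C)CCC(=O)[C@@H]2C)=C(O)C1=O | target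

## Step count and risks

Total steps: 12. Longest linear sequence: 8 (steps 1–5, 10, 11, 12); the arene branch (steps 6–9) joins at step 10.

The three steps most likely to fail:

Step 10. The bis(boronate) carries a neopentyl-type substituent and its two boron groups are diastereotopic, so transmetalation may be slow or poorly selective. The fallback sets out from 13 and 22 and comes back at 24. Both C–B bonds of 13 are oxidised with NaBO3·4H2O in THF/H2O to the keto aldehyde 2-[(1S,2R,6R)-1,2,6-trimethyl-3-oxocyclohexyl]acetaldehyde F3. Bromide 22 is converted with CrCl2 and catalytic NiCl2, in the presence of a chiral sulfonamide ligand, into the alkenylchromium species dichloro[(2E)-4-[3-chloro-2,6-bis(methoxymethoxy)-4-methylphenyl]but-2-en-2-yl]chromium F4, which adds to the aldehyde of F3 (Nozaki–Hiyama–Kishi reaction, aldehyde-selective over the ketone) and gives 24 directly. Here C9 reacts as the electrophile, and the ligand, or chromatography of the C9 epimers, controls the carbinol centre.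

Step 5. The vinyl group sits on a quaternary carbon and a ketone is present, so the nickel relay may stall. The fallback sets out from 11 and comes back at 13. Ozonolysis of 11 (O3, CH2Cl2, −78 °C; Me2S) gives the keto aldehyde (1S,2R,6R)-1,2,6-trimethyl-3-oxocyclohexane-1-carbaldehyde F1. Homologation of this non-enolisable aldehyde with dimethyl (1-diazo-2-oxopropyl)phosphonate (K2CO3, MeOH) gives the alkyne (2R,3S,4R)-3-ethynyl-2,3,4-trimethylcyclohexan-1-one F2. Rhodium-catalysed double hydroboration ([Rh(cod)Cl]2, dppb, HBpin, 1,2-dichloroethane, rt), which is chemoselective for C–C multiple bonds over the ketone, passes through 12 and gives 13.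

Step 11. Removing the acetals next to an ionisable allylic alcohol may trigger cyclisation of a phenol onto the allyl system. The fallback sets out from 22 and comes back at 26. The acetals are removed before the coupling, where nothing is acid-sensitive: HCl in MeOH at rt converts 22 into 2-[(2E)-3-bromobut-2-en-1-yl]-4-chloro-5-methylbenzene-1,3-diol F5. F5 is then coupled with 13 under the conditions of step 10, with extra KOH for the two phenols, to the boronate (2R,3S,4R)-3-[(2S,3E)-5-(3-chloro-2,6-dihydroxy-4-methylphenyl)-3-methyl-2-(4,4,5,5-tetramethyl-1,3,2-dioxaborolan-2-yl)pent-3-en-1-yl]-2,3,4-trimethylcyclohexan-1-one F6, which is not isolated. Oxidation with NaBO3·4H2O, milder than alkaline peroxide towards the resorcinol, gives 26.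

Further compounds
F1 | step 5 | (1S,2R,6R)-1,2,6-trimethyl-3-oxocyclohexane-1-carbaldehyde | O=C[C@@]1(C)[C@H](C)CCC(=O)[C@@H]1C
F2 | step 5 | (2R,3S,4R)-3-ethynyl-2,3,4-trimethylcyclohexan-1-one | C#C[C@@]1(C)[C@H](C)CCC(=O)[C@@H]1C
F3 | step 10 | 2-[(1S,2R,6R)-1,2,6-trimethyl-3-oxocyclohexyl]acetaldehyde | O=CC[C@@]1(C)[C@H](C)CCC(=O)[C@@H]1C
F4 | step 10 | dichloro[(2E)-4-[3-chloro-2,6-bis(methoxymethoxy)-4-methylphenyl]but-2-en-2-yl]chromium | Cc1cc(OCOC)c(C/C=C(\C)[Cr](Cl)Cl)c(OCOC)c1Cl
F5 | step 11 | 2-[(2E)-3-bromobut-2-en-1-yl]-4-chloro-5-methylbenzene-1,3-diol | Cc1cc(O)c(C/C=C(\C)Br)c(O)c1Cl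
F6 | step 11 | (2R,3S,4R)-3-[(2S,3E)-5-(3-chloro-2,6-dihydroxy-4-methylphenyl)-3-methyl-2-(4,4,5,5-tetramethyl-1,3,2-dioxaborolan-2-yl)pent-3-en-1-yl]-2,3,4-trimethylcyclohexan-1-one | Cc1cc(O)c(C/C=C(\C)[C@@H](B2OC(C)(C)C(C)(C)O2)C[C@@]3(C)[C@H](C)CCC(=O)[C@@H]3C)c(O)c1Cl
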